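**Retrosynthetic overview**
- Target 10 ⇐ tetraacetate 9 by chemoselective aminolysis of the three aryl acetates; the C3 alkyl acetate stays.
- C1–aryl bond ⇐ anti-Markovnikov hydroboration of the vinyl group of allylic acetate 4, then B-alkyl Suzuki coupling with 4-bromocatechol diacetate 6.
- Key disconnection, the C3–O bond ⇐ enantioselective allylic C–H acetoxylation of the terminal olefin of diene 3; this sets the only stereocentre and installs the acetate that is carried to the end.
- C7–aryl bond ⇐ mono-Heck arylation of hepta-1,6-diene (all seven chain carbons) with 4-iodophenyl acetate.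
- No ring is formed; both benzene rings come with the starting materials.

Assumption: the ligand enantiomer in step 2 is taken to be the one that delivers the (S) acetate, and 1, 2, 5 and 7 are taken as catalogue chemicals.

The target was read as (3S,6E): at C3 the priorities are O > CH2CH2-aryl (catechol arm) > CH2CH2CH=CH-aryl > H.

**Step 1**
Reactants: 1 4-iodophenyl acetate; 2 hepta-1,6-diene (4 equiv)
Product: 3 4-[(1E)-hepta-1,6-dien-1-yl]phenyl acetate
Conditions: Pd(OAc)2 (5 mol%), Bu4NCl, NaHCO3, DMF, 45 °C
Reagents that add atoms: none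
Why: Mizoroki–Heck reaction under ligand-free phase-transfer (Jeffery) conditions, in which oxidative addition of the aryl iodide, syn-insertion at the terminal carbon and syn-β-hydride elimination give the conjugated (E)-styrene, and the excess of the symmetric diene holds the reaction at mono-arylation.

**Step 2**
Reactants: 3 4-[(1E)-hepta-1,6-dien-1-yl]phenyl acetate
Product: 4 (3S,6E)-7-(4-acetoxyphenyl)hepta-1,6-dien-3-yl acetate
Conditions: Pd(OAc)2 (10 mol%), 4-tert-butyl-2-{2-[(4-methylphenyl)sulfinyl]phenyl}-4,5-dihydro-1,3-oxazole (12 mol%; the like diastereomer, its enantiomer chosen to give the (S) acetate), 2,6-dimethyl-1,4-benzoquinone (1.5 equiv), AcOH (10 equiv), 1,4-dioxane, 45 °C, 48 h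
Reagents that add atoms: acetic acid, CC(=O)O
Why: Proposed new method: enantioselective intermolecular branched allylic C–H acetoxylation of an unactivated terminal olefin, in which divalent palladium held by the chiral sulfoxide–oxazoline cleaves the C–H bond next to the terminal olefin (sulfoxide-assisted, acetate as internal base) to a π-allyl palladium acetate, the quinone then binds and triggers inner-sphere C–O bond formation at the internal allyl terminus while the oxazoline arm with its tert-butyl group stays on the metal, so that fast π–σ–π equilibration of the allyl followed by ligand-controlled acetate delivery to one face sets the (S) centre, and the zerovalent palladium released is reoxidised by the quinone; the internal styrenyl olefin is left alone because sulfoxide-ligated palladium activates only terminal olefins; closest known reaction type: the racemic branched-selective allylic C–H acetoxylation of terminal olefins with Pd(OAc)2, a bis-sulfoxide and benzoquinone, and the enantioselective intramolecular allylic C–H etherification with Pd(OAc)2 and chiral sulfoxide–oxazolines.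

**Step 3**
Reactants: 5 4-bromobenzene-1,2-diol
Product: 6 4-bromo-1,2-phenylene diacetate
Conditions: Ac2O (2.5 equiv), pyridine, DMAP (cat.), CH2Cl2, 0 °C to rt
Reagents that add atoms: acetic anhydride, CC(=O)OC(C)=O
Why: Standard base-mediated O-acetylation (nucleophilic acyl substitution) masks the oxidation- and base-sensitive catechol with the same acyl group that is used on the other phenol.

**Step 4**
Reactants: 4 (3S,6E)-7-(4-acetoxyphenyl)hepta-1,6-dien-3-yl acetate; 7 9-borabicyclo[3.3.1]nonane (1.2 equiv, handled as its dimer); 6 4-bromo-1,2-phenylene diacetate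
Product: 9 4-[(3S,6E)-3-acetoxy-7-(4-acetoxyphenyl)hept-6-en-1-yl]-1,2-phenylene diacetate, via B-alkyl-9-BBN adduct 8 (not isolated)
Conditions: 7, THF, 0 °C to rt; then 6, PdCl2(dppf) (5 mol%), powdered K3PO4 (3 equiv), DMF, 50 °C
Reagents that add atoms: none
Why: 9-BBN hydroborates only the monosubstituted vinyl group, anti-Markovnikov (the internal styrenyl olefin reacts far more slowly), and the primary alkylborane then undergoes B-alkyl Suzuki–Miyaura coupling with the aryl bromide under a non-aqueous phosphate base that spares the acetates; the C3 centre is not touched.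

**Step 5**
Reactants: 9 4-[(3S,6E)-3-acetoxy-7-(4-acetoxyphenyl)hept-6-en-1-yl]-1,2-phenylene diacetate
Product: 10 (3S,6E)-1-(3,4-dihydroxyphenyl)-7-(4-hydroxyphenyl)hept-6-en-3-yl acetate
Conditions: pyrrolidine (4 equiv), THF, 0 °C to rt, argon; pH 5 phosphate buffer work-up
Reagents that add atoms: none
Why: Chemoselective ester aminolysis, in which phenyl esters react with a secondary amine orders of magnitude faster than a secondary alkyl acetate (phenoxide is the better leaving group), so the three aryl acetates are removed while the C3 acetate and its configuration are kept.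

**Compound list**
1 | 4-iodophenyl acetate | CC(=O)Oc1ccc(I)cc1 | starting material
2 | hepta-1,6-diene | C=CCCCC=C | starting material
3 | 4-[(1E)-hepta-1,6-dien-1-yl]phenyl acetate | CC(=O)Oc1ccc(/C=C/CCCC=C)cc1 | intermediate
4 | (3S,6E)-7-(4-acetoxyphenyl)hepta-1,6-dien-3-yl acetate | CC(=O)O[C@@H](CC/C=C/c1ccc(OC(C)=O)cc1)C=C | intermediate
5 | 4-bromobenzene-1,2-diol (4-bromocatechol) | Oc1ccc(Br)cc1O | starting material
6 | 4-bromo-1,2-phenylene diacetate | CC(=O)Oc1ccc(Br)cc1OC(C)=O | intermediate
7 | 9-borabicyclo[3.3.1]nonane (9-BBN, used as its dimer) | B1C2CCCC1CCC2 | starting material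
8 | (3R,6E)-7-(4-acetoxyphenyl)-1-(9-borabicyclo[3.3.1]nonan-9-yl)hept-6-en-3-yl acetate (same spatial arrangement as 4; the descriptor changes only through the priority rules) | CC(=O)O[C@@H](CC/C=C/c1ccc(OC(C)=O)cc1)CCB1C2CCCC1CCC2 | intermediate
9 | 4-[(3S,6E)-3-acetoxy-7-(4-acetoxyphenyl)hept-6-en-1-yl]-1,2-phenylene diacetate | CC(=O)O[C@@H](CC/C=C/c1ccc(OC(C)=O)cc1)CCc1ccc(OC(C)=O)c(OC(C)=O)c1 | intermediate
10 | (3S,6E)-1-(3,4-dihydroxyphenyl)-7-(4-hydroxyphenyl)hept-6-en-3-yl acetate | CC(=O)O[C@@H](CC/C=C/c1ccc(O)cc1)CCc1ccc(O)c(O)c1 | target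

**Totals**
Total step count: 5. Longest linear sequence: 4 (steps 1, 2, 4, 5); step 3 is a one-step side branch.

**Three steps most likely to fail**

Step 2 (the proposed new step). The risks are:
- low enantioselectivity;
- erosion of the branched-to-linear ratio if acetate attacks from outside the metal;
- palladium-hydride cycloisomerisation of the 1,6-diene.

The fallback uses known chemistry, sets out from 3 and comes back at 4. The established racemic branched acetoxylation (Pd(OAc)2, 1,2-bis(phenylsulfinyl)ethane, 1,4-benzoquinone, AcOH, dioxane, 43 °C) gives racemic (6E)-7-(4-acetoxyphenyl)hepta-1,6-dien-3-yl acetate F2. K2CO3 in MeOH removes both acetyl groups to give racemic 4-[(1E)-5-hydroxyhepta-1,6-dien-1-yl]phenol F3. Kinetic resolution with Candida antarctica lipase B and vinyl acetate in MTBE at 30 °C, stopped near half conversion, acylates the (S)-carbinol (vinyl as the medium group, the long chain as the large group). This gives (3S,6E)-7-(4-hydroxyphenyl)hepta-1,6-dien-3-yl acetate F4, which is separated from the unreacted (R)-alcohol. Ac2O and pyridine then cap the phenol to give 4.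

Step 1. Heck arylation of an unactivated terminal olefin can give the 2-aryl regioisomer, the non-conjugated 1-aryl-2-ene isomer, double arylation, or cyclisation of the alkylpalladium intermediate onto the second olefin. The fallback sets out from 1 and comes back at 3. Alkyne-selective syn-hydroboration of commercial hept-1-en-6-yne with pinacolborane (Cp2Zr(H)Cl 5 mol%, Et3N 10 mol%, 60 °C) gives 2-[(1E)-hepta-1,6-dien-1-yl]-4,4,5,5-tetramethyl-1,3,2-dioxaborolane F1. Suzuki–Miyaura coupling of F1 with 1 (Pd(PPh3)4, CsF, 1,4-dioxane, 80 °C; the fluoride base spares the aryl acetate) gives 3 with the olefin position and E geometry fixed by the boronate.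

Step 4. The basic coupling medium may cleave the alkyl acetate, or the alkylborane may transmetalate slowly and be lost by protodeboronation. Partial loss of aryl acetates is harmless because step 5 removes them. The fallback sets out from 8 (made in the flask from 4 and 7 as before) and comes back at 9. Oxidation of 8 with anhydrous Me3NO (THF, 60 °C, neutral work-up) gives 4-[(1E,5S)-5-acetoxy-7-hydroxyhept-1-en-1-yl]phenyl acetate F5. F5 is used at once to avoid 1,3-acyl shift and is converted with PPh3, I2 and imidazole (CH2Cl2, 0 °C) to 4-[(1E,5S)-5-acetoxy-7-iodohept-1-en-1-yl]phenyl acetate F6. Nickel-catalysed reductive cross-electrophile coupling of F6 with aryl bromide 6 (NiI2 10 mol%, 4,4'-di-tert-butyl-2,2'-bipyridine, zinc dust, NaI, DMPU, 60 °C; neutral, ester-tolerant) gives 9.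

**Further compounds**
F1 | step 1 | 2-[(1E)-hepta-1,6-dien-1-yl]-4,4,5,5-tetramethyl-1,3,2-dioxaborolane | C=CCCC/C=C/B1OC(C)(C)C(C)(C)O1
F2 | step 2 | racemic (6E)-7-(4-acetoxyphenyl)hepta-1,6-dien-3-yl acetate | CC(=O)OC(CC/C=C/c1ccc(OC(C)=O)cc1)C=C
F3 | step 2 | racemic 4-[(1E)-5-hydroxyhepta-1,6-dien-1-yl]phenol | OC(CC/C=C/c1ccc(O)cc1)C=C
F4 | step 2 | (3S,6E)-7-(4-hydroxyphenyl)hepta-1,6-dien-3-yl acetate | CC(=O)O[C@@H](CC/C=C/c1ccc(O)cc1)C=C
F5 | step 4 | 4-[(1E,5S)-5-acetoxy-7-hydroxyhept-1-en-1-yl]phenyl acetate | CC(=O)O[C@@H](CC/C=C/c1ccc(OC(C)=O)cc1)CCO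
F6 | step 4 | 4-[(1E,5S)-5-acetoxy-7-iodohept-1-en-1-yl]phenyl acetate | CC(=O)O[C@@H](CC/C=C/c1ccc(OC(C)=O)cc1)CCI
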